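Birch, the richer in Z of the two earlier runs, is where I read the curve of J, the complex with two ligands exchanged, which here counts D too.

| flask | E | Z | remark | time |
|---|---|---|---|---|
| larch | 0.10 M | 0.071 M | run made earlier |  |
| birch | 0.10 M | 0.42 M | run made earlier |  |
| dusk | 0.10 M | 0.300 M |  | 80 min |
| winter | 0.10 M | 0.0500 M |  | 80 min |
| noon | 0.10 M | 0.0800 M |  | 80 min |

| run | time / min | J / % |
|---|---|---|
| larch | 8.00 | 0.4 |
| larch | 15.0 | 0.1 |
| larch | 25.0 | 0.3 |
| larch | 30.0 | 0.3 |
| larch | 40.0 | 0.6 |
| larch | 50.0 | 0.9 |
| larch | 60.0 | 2.0 |
| birch | 8.00 | 1.6 |
| birch | 15.0 | 4.1 |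
| birch | 25.0 | 9.3 |
| birch | 30.0 | 12.3 |
| birch | 40.0 | 17.9 |
| birch | 50.0 | 23.8 |
| birch | 60.0 | 29.1 |

(scatter of a reading: 0.3 percentage points)

- for J the D are counted in
- on the list of suspects stand: E + Z -> G + L; L + Z <-> G + J; J + Z <-> D

* which of these holds the largest part of the E at the end of dusk (E / J / L)
* which of these holds the largest part of the E at the end of winter (E / J / L)
* which of these holds the largest part of the E at the end of noon (E / J / L)
* amount of J at the end of dusk, in percent of the E charged

In birch, J read 1.6% after 8.00 min, and the list of suspects puts L between E and J. From 30.0 min to 60.0 min it rose 17 percentage points along a nearly straight line, and drawing that line back to zero put the knee at 8.04 min. No level showed by the last reading, 29.1%, and the ceiling is the whole E charged.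

Each suspected exchange takes one Z, so where Z stays near its charge each forward step is nearly pseudo-first-order, a clock whose speed goes with Z. At the same charge of E, equal products of Z and time should then give roughly equal J. Larch gave a rough test, with its Z below its E: its charged Z times 60.0 min makes 4.26 M·min, which birch reached near 10.1 min, between its first two readings, where they give J about 2.37%, and larch read 2.0%.

But Z falls, so I replaced its curve by its mean, guessing a loss of one Z per E charged by the end. For dusk that mean is 0.250 M, which over 80 min makes 20.0 M·min; this product of mean Z and time is the Z dose. With the same guess, birch reached that dose at 54.1 min, where its readings give J about 25.9%. Taking the charged Z in both flasks instead raises this reckoned J by 1.6 points.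

The forecast, made from the same runs, named L for dusk, E for winter and E for noon, with J at 24% in dusk on a dose of 19 M·min, and read the curve so: “That fits two slow consecutive steps, with L building up and then feeding J.” Its J is lower than my 25.9%.

    E + Z → G + L (k = 0.0555 /M/min)
    L + Z ⇌ G + J (K = 1.10, k = 0.0466 /M/min)
    J + Z ⇌ D, settled at all times (K = 187 /M)

Dusk ended with L at 40.1%, E at 34.8% and J at 25.1%, while E led winter at 83.7% and noon at 75.3%, as forecast. Dusk's Z ended at 62% of its charge, so the mean of its end points gives a dose of 19.4 M·min, against my 20.0 M·min. For a neighbour of dusk with 0.025 M of E, the same end-point mean gives 22.7 M·min, and birch's straight stretch carried on from 25.9% to that dose gives J about 30.0%; the neighbour gave 31.8%. Dusk had not come to rest: at 800 min J stood 52 points higher, at 76.9%, with L at 21.6%, E at 1.43% and Z, of its charge, at 18.1%.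

Readings and results were generated by integration on assumed constants; the scatter is artificial.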